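The data are calculated for substances that don't exist; noise was put on by code.

I decided to reckon the new flask from one number read off the two runs, and to leave any scheme until later.

| setting | green | ochre | flask |
|---|---|---|---|
| D | 0.026 M | 0.058 M | 0.039 M |
| remark | run made earlier | run made earlier |  |
| time |  |  | 4.0 min |

| run | time / min | Z / % |
|---|---|---|
| green | 0.167 | 10.7 |
| green | 0.250 | 12.3 |
| green | 0.500 | 13.2 |
| green | 1.00 | 12.5 |
| green | 2.00 | 9.1 |
| green | 4.00 | 4.5 |
| ochre | 0.167 | 8.7 |
| ochre | 0.250 | 9.6 |
| ochre | 0.500 | 10.9 |
| ochre | 1.00 | 9.1 |
| ochre | 2.00 | 7.8 |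
| ochre | 4.00 | 4.6 |

(readings scatter by 0.5 percentage points)

- when, up to 4.0 min, the flask holds most Z
- the amount of Z, in percent of the D charged, at that time



In slow motion the runs read as a rise, a top and a fall. In the first instants Z, an intermediate, climbed fast: by 0.167 min green held 10.7 % and ochre 8.7 %, so the more dilute run was already ahead. In the middle both runs read highest at 0.500 min, green at 13.2 % and ochre at 10.9 %, on a grid too coarse to part their times. At 4.00 min green read 4.5 % and ochre 4.6 %, so the gap seen at the top could no longer be read there, and the height of the peak was the thing I carried. I therefore took the dilution gain, the points of peak Z won per unit of ln(concentration) lost, which is the difference of the two tops over the logarithm of the concentration ratio: g = 2.9 percentage points. Stepping down from green to the concentration of the flask, g gave me 12.0 %, and I kept the shared time of 0.500 min; the two tops behind g are readings, each carrying a scatter of 0.5 points, and that time is a point of the coarse grid.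

The forecast said 12.1 % (range 11.2 % to 13 %) at 0.45 min (range 0.3 min to 0.65 min), holding that “More dilute gives more ring”; its time stood earlier than mine.

The flask gave 12.0 % at 0.533 min, later than the forecast's time by a factor of 1.18, beside the 12.0 % that g had given. At that moment E, each counted as the two D it holds, stood at 49.2 % of the D charged, the largest share in the flask.

    D ⇌ Z (K = 3.69, k = 0.0203 s⁻¹)
    2 D ⇌ E (K = 75.0 M⁻¹, k = 1.57 M⁻¹ s⁻¹)
    Z ⇌ G (K = 0.130, k = 0.0159 s⁻¹)
    Z → Q (k = 0.0373 s⁻¹)

On a neighbour flask charged with 0.0097 M of D, more dilute than green, g steps up from green to 16.0 %. The computed best there is 18.0 %, higher than g's figure.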